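**Retrosynthetic overview**

1. The trans-chlorohydrin C9(Cl)–C10(OH) of target 25 is read as a cis-9,10-epoxide opened by chloride at C9. The epoxide comes from a ring alkene by oxygen delivery from the C6 hydroxyl, and the Z-enyne from a C3–C4 alkyne by iodination, diimide reduction and Sonogashira coupling.
2. C6–Cl and C13–Br are put in by SN2 inversion of the C6 and C13 alcohols, so the ring precursor is the Δ9-oxepene 15.
3. Key disconnection: 15 is cut at C8–C9 and O–C12 into the terminal oxirane 5 (O, C7, C8) and the Z-alkenyllithium 13 (C9 to C12), which carries the C12–C13 oxirane. This is a formal [4+3] ring expansion of an oxirane to an oxepene by an alkoxide relay between two epoxides.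
4. Enabling feature: the ring oxygen lies between C7 and C12, and each has an exocyclic heteroatom-bearing neighbour (C6, C13) in the pattern of an opened epoxide, while C9/C10 is a masked Z-alkene. The oxepane is therefore the oxirane O–C7–C8 enlarged by the four carbons C9–C12.
5. Ring order: the oxepene (step 8) is the only ring of the target; a temporary 9,10-oxirane is fused on in step 11 and opened in step 17. Absolute configuration comes from two Sharpless epoxidations (steps 2 and 4).

Key step: step 8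

Remark: carbons are numbered C1 (alkyne CH) to C15 (ethyl CH3) as in the target. Compounds 1, 2, 6 and 8 are assumed to be commercial.

**Route**

Step 1
Reactants: 1 acrolein (prop-2-enal); 2 3-bromo-1-(trimethylsilyl)prop-1-yne
Product: 3 rac-6-(trimethylsilyl)hex-1-en-5-yn-3-ol
Conditions: Zn dust, THF, 0 °C; then 1, −78 → 0 °C; aq NH4Cl
Reagents that add atoms: none
Why: Barbier-type propargylation, in which the allenylzinc bromide from 2 should add 1,2 to the aldehyde through an SE2′ transition state to give the homopropargylic alcohol; the carbinol center forms racemic and is resolved in step 2.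

Step 2
Reactants: 3 rac-6-(trimethylsilyl)hex-1-en-5-yn-3-ol
Product: 4 (1S)-1-[(2R)-oxiran-2-yl]-4-(trimethylsilyl)but-3-yn-1-ol
Conditions: Ti(OiPr)4 (cat.), L-(+)-diisopropyl tartrate (cat.), t-BuOOH (0.45 equiv), 4 Å molecular sieves, CH2Cl2, −20 °C
Reagents that add atoms: tert-butyl hydroperoxide CC(C)(C)OO
Why: Sharpless kinetic resolution of a secondary allylic alcohol, in which the L-(+)-tartrate catalyst should epoxidize the (S)-enantiomer fast and anti (erythro) to the carbinol substituent, setting C6 (S, as the alcohol) and C7 (R) together by catalyst control while the (R)-enantiomer of 3 stays behind and is separated.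

Step 3
Reactants: 4 (1S)-1-[(2R)-oxiran-2-yl]-4-(trimethylsilyl)but-3-yn-1-ol
Product: 5 tert-butyl(dimethyl){[(1S)-1-[(2R)-oxiran-2-yl]-4-(trimethylsilyl)but-3-yn-1-yl]oxy}silane
Conditions: TBSCl, imidazole, DMF, 0 °C → rt
Reagents that add atoms: tert-butyldimethylsilyl chloride CC(C)(C)[Si](C)(C)Cl
Why: silyl ether formation without a free alkoxide, which avoids the Payne rearrangement open to this epoxy alcohol; no stereocenter is touched.

Step 4
Reactants: 6 (E)-pent-2-en-1-ol
Product: 7 [(2S,3S)-3-ethyloxiran-2-yl]methanol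
Conditions: Ti(OiPr)4 (cat.), L-(+)-diethyl tartrate (cat.), t-BuOOH, 4 Å molecular sieves, CH2Cl2, −20 °C
Reagents that add atoms: tert-butyl hydroperoxide CC(C)(C)OO
Why: Sharpless asymmetric epoxidation of a primary E-allylic alcohol, in which the L-(+)-tartrate catalyst should deliver oxygen to the face that gives the (2S,3S)-trans-epoxide, setting C12 and C13 by catalyst control.

Step 5
Reactants: 7 [(2S,3S)-3-ethyloxiran-2-yl]methanol; 8 ethynyltrimethylsilane
Product: 10 (2S,3S)-2-ethyl-3-[3-(trimethylsilyl)prop-2-yn-1-yl]oxirane, via epoxy triflate 9 (not isolated)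
Conditions: Tf2O, 2,6-lutidine, CH2Cl2, −78 °C; then LiC≡CSiMe3 (from 8 and n-BuLi), THF/DMPU, −78 → −20 °C
Reagents that add atoms: none
Why: triflation of the primary alcohol followed by SN2 displacement with a lithium acetylide at low temperature, where the primary triflate should react far faster than the oxirane; no stereocenter is touched.

Step 6
Reactants: 10 (2S,3S)-2-ethyl-3-[3-(trimethylsilyl)prop-2-yn-1-yl]oxirane
Product: 11 (2S,3S)-2-ethyl-3-(3-iodoprop-2-yn-1-yl)oxirane
Conditions: NIS, AgNO3 (cat.), DMF, rt, dark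
Reagents that add atoms: N-iodosuccinimide O=C1CCC(=O)N1I
Why: silver-catalysed iododesilylation of an alkynylsilane gives the 1-iodoalkyne directly and should leave the epoxide untouched.

Step 7
Reactants: 11 (2S,3S)-2-ethyl-3-(3-iodoprop-2-yn-1-yl)oxirane
Product: 12 (2S,3S)-2-ethyl-3-[(2Z)-3-iodoprop-2-en-1-yl]oxirane
Conditions: 2-nitrobenzenesulfonylhydrazide, Et3N, THF/i-PrOH, rt
Reagents that add atoms: none
Why: diimide reduction, in which diimide from the sulfonylhydrazide adds hydrogen syn to the iodoalkyne and should give the Z-iodoalkene without cleaving the C–I bond or the epoxide.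

Step 8
Reactants: 12 (2S,3S)-2-ethyl-3-[(2Z)-3-iodoprop-2-en-1-yl]oxirane; 5 tert-butyl(dimethyl){[(1S)-1-[(2R)-oxiran-2-yl]-4-(trimethylsilyl)but-3-yn-1-yl]oxy}silane
Product: 15 (1S)-1-[(2R,7R)-7-[(1S)-1-{[tert-butyl(dimethyl)silyl]oxy}-4-(trimethylsilyl)but-3-yn-1-yl]-2,3,6,7-tetrahydrooxepin-2-yl]propan-1-ol, via alkenyllithium 13 (not isolated), via lithium alkoxide 14 (not isolated)
Conditions: 12, t-BuLi (2 equiv), Et2O, −78 °C; then 5 (excess) and BF3·OEt2, −78 °C; then further BF3·OEt2, CH2Cl2, −78 → 0 °C, same flask; aq NaHCO3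
Reagents that add atoms: none
Why: Proposed new method: iodine–lithium exchange gives the configurationally stable Z-alkenyllithium 13, which opens the BF3-activated terminal oxirane of 5 at C8, and the alkoxide at O7 released in this way (14) attacks the BF3-activated internal oxirane at C12 with inversion, closing the oxepene and leaving the alkoxide on C13; BF3 acts as promoter and is not consumed. The closest known reaction types are the BF3-promoted opening of terminal epoxides by alkenyllithiums and the Lewis-acid-promoted cyclization of Z-configured hydroxy epoxides to 2,7-disubstituted oxepenes, here joined as a relay in one flask. The oxepene closes in the 7-exo-tet mode (O7 to C12), the Z double bond of the tether holding the two ends close and the 8-endo path to C13 being disfavoured by ring size. No stereocenter is created: C6 and C7 come unchanged from 5, C12 is inverted and C13 retained from the trans-oxirane of 12, so the 7,12-trans relation of the ring follows from the two Sharpless epoxidations and not from ring thermodynamics. The step needs chemoselectivity of 13 for the terminal oxirane of 5 over the internal oxirane of a second molecule of 12 or 13; the unhindered CH2 terminus, the low temperature and the excess of 5 should secure it. Self-destruction of 13 would require a cyclobutene-forming 4-exo or a 5-endo opening, both disfavoured.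

Step 9
Reactants: 15 (1S)-1-[(2R,7R)-7-[(1S)-1-{[tert-butyl(dimethyl)silyl]oxy}-4-(trimethylsilyl)but-3-yn-1-yl]-2,3,6,7-tetrahydrooxepin-2-yl]propan-1-ol
Product: 16 tert-butyl({(1S)-1-[(2R,7R)-7-[(1R)-1-bromopropyl]-2,3,6,7-tetrahydrooxepin-2-yl]-4-(trimethylsilyl)but-3-yn-1-yl}oxy)dimethylsilane
Conditions: CBr4, P(n-C8H17)3, toluene, 70 °C
Reagents that add atoms: tetrabromomethane BrC(Br)(Br)Br
Why: Appel-type bromination, in which bromide displaces the oxyphosphonium group with inversion and turns the (13S)-alcohol into the (13R)-bromide of the target; the trialkylphosphine variant is the usual choice for hindered alcohols next to an ether oxygen.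

Step 10
Reactants: 16 tert-butyl({(1S)-1-[(2R,7R)-7-[(1R)-1-bromopropyl]-2,3,6,7-tetrahydrooxepin-2-yl]-4-(trimethylsilyl)but-3-yn-1-yl}oxy)dimethylsilane
Product: 17 (1S)-1-[(2R,7R)-7-[(1R)-1-bromopropyl]-2,3,6,7-tetrahydrooxepin-2-yl]-4-(trimethylsilyl)but-3-yn-1-ol
Conditions: p-TsOH·H2O (cat.), MeOH, rt
Reagents that add atoms: none
Why: acid-catalysed methanolysis of the secondary TBS ether; the alkynylsilane, the bromide and the ring alkene should be stable to dilute acid.

Step 11
Reactants: 17 (1S)-1-[(2R,7R)-7-[(1R)-1-bromopropyl]-2,3,6,7-tetrahydrooxepin-2-yl]-4-(trimethylsilyl)but-3-yn-1-ol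
Product: 18 (1S)-1-[(1R,3R,5R,7S)-5-[(1R)-1-bromopropyl]-4,8-dioxabicyclo[5.1.0]octan-3-yl]-4-(trimethylsilyl)but-3-yn-1-ol
Conditions: VO(acac)2 (cat.), t-BuOOH, CH2Cl2, 0 °C → rt
Reagents that add atoms: tert-butyl hydroperoxide CC(C)(C)OO
Why: hydroxyl-directed epoxidation of a bishomoallylic alcohol, in which the vanadate ester of the C6 hydroxyl can reach the ring alkene only on the face that carries the C7 side chain and should set C9 (R) and C10 (S) by substrate control; the alkyne is inert, and the syn epoxy alcohol cannot cyclize because the hydroxyl has no access to the rear of the oxirane.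

Step 12
Reactants: 18 (1S)-1-[(1R,3R,5R,7S)-5-[(1R)-1-bromopropyl]-4,8-dioxabicyclo[5.1.0]octan-3-yl]-4-(trimethylsilyl)but-3-yn-1-ol
Product: 20 (1R,3R,5R,7S)-5-[(1R)-1-bromopropyl]-3-[(1R)-1-chloro-4-(trimethylsilyl)but-3-yn-1-yl]-4,8-dioxabicyclo[5.1.0]octane, via triflate 19 (not isolated)
Conditions: Tf2O, pyridine, CH2Cl2, −78 °C; then n-Bu4NCl, −78 → 0 °C
Reagents that add atoms: tetrabutylammonium chloride CCCC[N+](CCCC)(CCCC)CCCC.[Cl-]
Why: triflation and SN2 displacement by chloride invert C6 to the (R)-chloride of the target; the triflate should be displaced well below the temperature at which chloride opens the epoxide or exchanges with the C13 bromide.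

Step 13
Reactants: 20 (1R,3R,5R,7S)-5-[(1R)-1-bromopropyl]-3-[(1R)-1-chloro-4-(trimethylsilyl)but-3-yn-1-yl]-4,8-dioxabicyclo[5.1.0]octane
Product: 21 (1R,3R,5R,7S)-5-[(1R)-1-bromopropyl]-3-[(1R)-1-chloro-4-iodobut-3-yn-1-yl]-4,8-dioxabicyclo[5.1.0]octane
Conditions: NIS, AgNO3 (cat.), DMF, rt, dark
Reagents that add atoms: N-iodosuccinimide O=C1CCC(=O)N1I
Why: silver-catalysed iododesilylation of the alkynylsilane, as in step 6; the catalytic silver salt should not ionize the deactivated β-alkoxy bromide.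

Step 14
Reactants: 21 (1R,3R,5R,7S)-5-[(1R)-1-bromopropyl]-3-[(1R)-1-chloro-4-iodobut-3-yn-1-yl]-4,8-dioxabicyclo[5.1.0]octane
Product: 22 (1R,3R,5R,7S)-5-[(1R)-1-bromopropyl]-3-[(1R,3Z)-1-chloro-4-iodobut-3-en-1-yl]-4,8-dioxabicyclo[5.1.0]octane
Conditions: 2-nitrobenzenesulfonylhydrazide, Et3N, THF/i-PrOH, rt
Reagents that add atoms: none
Why: diimide reduction of the iodoalkyne by syn addition of hydrogen should give the Z-iodoalkene, as in step 7, and sets the C3–C4 geometry.

Step 15
Reactants: 22 (1R,3R,5R,7S)-5-[(1R)-1-bromopropyl]-3-[(1R,3Z)-1-chloro-4-iodobut-3-en-1-yl]-4,8-dioxabicyclo[5.1.0]octane; 8 ethynyltrimethylsilane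
Product: 23 (1R,3R,5R,7S)-5-[(1R)-1-bromopropyl]-3-[(1R,3Z)-1-chloro-6-(trimethylsilyl)hex-3-en-5-yn-1-yl]-4,8-dioxabicyclo[5.1.0]octane
Conditions: Pd(PPh3)4 (cat.), CuI (cat.), i-Pr2NH, THF, rt
Reagents that add atoms: none
Why: Sonogashira coupling of the Z-alkenyl iodide proceeds with retention of the double-bond geometry; the secondary alkyl halides and the epoxide should be inert to zerovalent palladium at room temperature.

Step 16
Reactants: 23 (1R,3R,5R,7S)-5-[(1R)-1-bromopropyl]-3-[(1R,3Z)-1-chloro-6-(trimethylsilyl)hex-3-en-5-yn-1-yl]-4,8-dioxabicyclo[5.1.0]octane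
Product: 24 (1R,3R,5R,7S)-5-[(1R)-1-bromopropyl]-3-[(1R,3Z)-1-chlorohex-3-en-5-yn-1-yl]-4,8-dioxabicyclo[5.1.0]octane
Conditions: K2CO3 (cat.), MeOH, 0 °C
Reagents that add atoms: none
Why: base-catalysed methanolysis of the C(sp)–Si bond frees the terminal alkyne; the epoxide and the alkyl halides should tolerate catalytic carbonate at 0 °C.

Step 17
Reactants: 24 (1R,3R,5R,7S)-5-[(1R)-1-bromopropyl]-3-[(1R,3Z)-1-chlorohex-3-en-5-yn-1-yl]-4,8-dioxabicyclo[5.1.0]octane
Product: 25 (2R,4S,5S,7R)-2-[(1R)-1-bromopropyl]-5-chloro-7-[(1R,3Z)-1-chlorohex-3-en-5-yn-1-yl]oxepan-4-ol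
Conditions: LiCl, AcOH, THF, rt
Reagents that add atoms: lithium chloride [Li+].[Cl-]
Why: acid-assisted SN2 opening of the epoxide by chloride is anti, so attack at C9 from the face opposite the oxirane oxygen gives the trans-chlorohydrin with (9S)-Cl and (10S)-OH; C9 is expected to be preferred because approach to C10 on that face meets the bromopropyl chain on C12, whereas the C7 chain lies on the face of the oxirane oxygen.

**Compound list**

1 | acrolein (prop-2-enal) | C=CC=O | starting material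
2 | 3-bromo-1-(trimethylsilyl)prop-1-yne | C[Si](C)(C)C#CCBr | starting material
3 | rac-6-(trimethylsilyl)hex-1-en-5-yn-3-ol | C=CC(O)CC#C[Si](C)(C)C | intermediate
4 | (1S)-1-[(2R)-oxiran-2-yl]-4-(trimethylsilyl)but-3-yn-1-ol | C[Si](C)(C)C#CC[C@H](O)[C@H]1CO1 | intermediate
5 | tert-butyl(dimethyl){[(1S)-1-[(2R)-oxiran-2-yl]-4-(trimethylsilyl)but-3-yn-1-yl]oxy}silane | C[Si](C)(C)C#CC[C@H](O[Si](C)(C)C(C)(C)C)[C@H]1CO1 | intermediate
6 | (E)-pent-2-en-1-ol | CC/C=C/CO | starting material
7 | [(2S,3S)-3-ethyloxiran-2-yl]methanol | CC[C@@H]1O[C@H]1CO | intermediate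
8 | ethynyltrimethylsilane | C#C[Si](C)(C)C | starting material
9 | [(2S,3S)-3-ethyloxiran-2-yl]methyl trifluoromethanesulfonate | CC[C@@H]1O[C@H]1COS(=O)(=O)C(F)(F)F | intermediate
10 | (2S,3S)-2-ethyl-3-[3-(trimethylsilyl)prop-2-yn-1-yl]oxirane | CC[C@@H]1O[C@H]1CC#C[Si](C)(C)C | intermediate
11 | (2S,3S)-2-ethyl-3-(3-iodoprop-2-yn-1-yl)oxirane | CC[C@@H]1O[C@H]1CC#CI | intermediate
12 | (2S,3S)-2-ethyl-3-[(2Z)-3-iodoprop-2-en-1-yl]oxirane | CC[C@@H]1O[C@H]1C/C=C\I | intermediate
13 | {(1Z)-3-[(2S,3S)-3-ethyloxiran-2-yl]prop-1-en-1-yl}lithium | CC[C@@H]1O[C@H]1C/C=C\[Li] | intermediate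
14 | lithium (4S,5R,7Z)-4-{[tert-butyl(dimethyl)silyl]oxy}-9-[(2S,3S)-3-ethyloxiran-2-yl]-1-(trimethylsilyl)non-7-en-1-yn-5-olate | C[Si](C)(C)C#CC[C@H](O[Si](C)(C)C(C)(C)C)[C@H](O[Li])C/C=C\C[C@@H]1O[C@H]1CC | intermediate
15 | (1S)-1-[(2R,7R)-7-[(1S)-1-{[tert-butyl(dimethyl)silyl]oxy}-4-(trimethylsilyl)but-3-yn-1-yl]-2,3,6,7-tetrahydrooxepin-2-yl]propan-1-ol | C[Si](C)(C)C#CC[C@H](O[Si](C)(C)C(C)(C)C)[C@H]1C/C=C\C[C@@H](O1)[C@@H](O)CC | intermediate
16 | tert-butyl({(1S)-1-[(2R,7R)-7-[(1R)-1-bromopropyl]-2,3,6,7-tetrahydrooxepin-2-yl]-4-(trimethylsilyl)but-3-yn-1-yl}oxy)dimethylsilane | C[Si](C)(C)C#CC[C@H](O[Si](C)(C)C(C)(C)C)[C@H]1C/C=C\C[C@@H](O1)[C@H](Br)CC | intermediate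
17 | (1S)-1-[(2R,7R)-7-[(1R)-1-bromopropyl]-2,3,6,7-tetrahydrooxepin-2-yl]-4-(trimethylsilyl)but-3-yn-1-ol | C[Si](C)(C)C#CC[C@H](O)[C@H]1C/C=C\C[C@@H](O1)[C@H](Br)CC | intermediate
18 | (1S)-1-[(1R,3R,5R,7S)-5-[(1R)-1-bromopropyl]-4,8-dioxabicyclo[5.1.0]octan-3-yl]-4-(trimethylsilyl)but-3-yn-1-ol | C[Si](C)(C)C#CC[C@H](O)[C@H]1C[C@H]2O[C@H]2C[C@@H](O1)[C@H](Br)CC | intermediate
19 | (1S)-1-[(1R,3R,5R,7S)-5-[(1R)-1-bromopropyl]-4,8-dioxabicyclo[5.1.0]octan-3-yl]-4-(trimethylsilyl)but-3-yn-1-yl trifluoromethanesulfonate | C[Si](C)(C)C#CC[C@H](OS(=O)(=O)C(F)(F)F)[C@H]1C[C@H]2O[C@H]2C[C@@H](O1)[C@H](Br)CC | intermediate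
20 | (1R,3R,5R,7S)-5-[(1R)-1-bromopropyl]-3-[(1R)-1-chloro-4-(trimethylsilyl)but-3-yn-1-yl]-4,8-dioxabicyclo[5.1.0]octane | C[Si](C)(C)C#CC[C@@H](Cl)[C@H]1C[C@H]2O[C@H]2C[C@@H](O1)[C@H](Br)CC | intermediate
21 | (1R,3R,5R,7S)-5-[(1R)-1-bromopropyl]-3-[(1R)-1-chloro-4-iodobut-3-yn-1-yl]-4,8-dioxabicyclo[5.1.0]octane | IC#CC[C@@H](Cl)[C@H]1C[C@H]2O[C@H]2C[C@@H](O1)[C@H](Br)CC | intermediate
22 | (1R,3R,5R,7S)-5-[(1R)-1-bromopropyl]-3-[(1R,3Z)-1-chloro-4-iodobut-3-en-1-yl]-4,8-dioxabicyclo[5.1.0]octane | I/C=C\C[C@@H](Cl)[C@H]1C[C@H]2O[C@H]2C[C@@H](O1)[C@H](Br)CC | intermediate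
23 | (1R,3R,5R,7S)-5-[(1R)-1-bromopropyl]-3-[(1R,3Z)-1-chloro-6-(trimethylsilyl)hex-3-en-5-yn-1-yl]-4,8-dioxabicyclo[5.1.0]octane | C[Si](C)(C)C#C/C=C\C[C@@H](Cl)[C@H]1C[C@H]2O[C@H]2C[C@@H](O1)[C@H](Br)CC | intermediate
24 | (1R,3R,5R,7S)-5-[(1R)-1-bromopropyl]-3-[(1R,3Z)-1-chlorohex-3-en-5-yn-1-yl]-4,8-dioxabicyclo[5.1.0]octane | C#C/C=C\C[C@@H](Cl)[C@H]1C[C@H]2O[C@H]2C[C@@H](O1)[C@H](Br)CC | intermediate
25 | (2R,4S,5S,7R)-2-[(1R)-1-bromopropyl]-5-chloro-7-[(1R,3Z)-1-chlorohex-3-en-5-yn-1-yl]oxepan-4-ol | C#C/C=C\C[C@@H](Cl)[C@H]1C[C@H](Cl)[C@@H](O)C[C@H]([C@H](Br)CC)O1 | target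

**Step count and risks**

Total step count: 17. Longest linear sequence: 14 steps (steps 4 to 17, from 6).

Steps most likely to fail:

Step 8 (the step that bears the label). The alkenyllithium may open the internal oxirane of a second molecule and oligomerize, the iodide left from the exchange may compete as a nucleophile during the warm stage, or the relay may stall at the open-chain alkoxide or close in the 8-endo mode. The fallback uses known chemistry only, sets out from 10 and 5 and comes back at 15. Compound 10 is desilylated with K2CO3 in MeOH to (2S,3S)-2-ethyl-3-(prop-2-yn-1-yl)oxirane F1. Its lithium acetylide (n-BuLi, THF, −78 °C) opens the terminal epoxide of 5 with BF3·OEt2 to give (4S,5R)-4-{[tert-butyl(dimethyl)silyl]oxy}-9-[(2S,3S)-3-ethyloxiran-2-yl]-1-(trimethylsilyl)nona-1,7-diyn-5-ol F2. The dialkyl alkyne is semihydrogenated with H2 over Pd/CaCO3 poisoned with Pb(OAc)2 and quinoline, the silyl-capped alkyne reacting more slowly, to (4S,5R,7Z)-4-{[tert-butyl(dimethyl)silyl]oxy}-9-[(2S,3S)-3-ethyloxiran-2-yl]-1-(trimethylsilyl)non-7-en-1-yn-5-ol F3. F3 is then cyclized 7-exo through its tributylstannyl ether ((Bu3Sn)2O, then Zn(OTf)2, toluene, heat) to 15.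

Step 17. Regiocontrol may be lost, with chloride entering at C10 because the flexible seven-membered ring does not enforce one opening mode. The fallback sets out from 24 and comes back at 24, turning the step into a recycle loop instead of relying on one-pass selectivity. The regioisomer (2R,4R,5R,7R)-7-[(1R)-1-bromopropyl]-5-chloro-2-[(1R,3Z)-1-chlorohex-3-en-5-yn-1-yl]oxepan-4-ol F4 is separated from 25 and closed back to the same epoxide 24 by anti displacement with K2CO3 in MeOH, and 24 is then resubmitted to step 17.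

Step 12. The C6 triflate may eliminate, the ring oxygen may participate, chloride may exchange with the C13 bromide, or chloride may open the epoxide early. The fallback sets out from 17 and comes back at 20 with the two operations in reverse order. The alcohol is chlorinated with inversion at the alkene stage by the Appel-type reaction (CCl4, P(n-C8H17)3, toluene, 80 °C) to (2R,7R)-2-[(1R)-1-bromopropyl]-7-[(1R)-1-chloro-4-(trimethylsilyl)but-3-yn-1-yl]-2,3,6,7-tetrahydrooxepine F5. F5 is then epoxidized with mCPBA (NaHCO3, CH2Cl2). The directing hydroxyl is given up, so the face selectivity rests only on shielding by the two side chains, and 20 may have to be separated from its face isomer.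

Further compounds
F1 | step 8 | (2S,3S)-2-ethyl-3-(prop-2-yn-1-yl)oxirane | CC[C@@H]1O[C@H]1CC#C
F2 | step 8 | (4S,5R)-4-{[tert-butyl(dimethyl)silyl]oxy}-9-[(2S,3S)-3-ethyloxiran-2-yl]-1-(trimethylsilyl)nona-1,7-diyn-5-ol | C[Si](C)(C)C#CC[C@H](O[Si](C)(C)C(C)(C)C)[C@H](O)CC#CC[C@@H]1O[C@H]1CC
F3 | step 8 | (4S,5R,7Z)-4-{[tert-butyl(dimethyl)silyl]oxy}-9-[(2S,3S)-3-ethyloxiran-2-yl]-1-(trimethylsilyl)non-7-en-1-yn-5-ol | C[Si](C)(C)C#CC[C@H](O[Si](C)(C)C(C)(C)C)[C@H](O)C/C=C\C[C@@H]1O[C@H]1CC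
F4 | step 17 | (2R,4R,5R,7R)-7-[(1R)-1-bromopropyl]-5-chloro-2-[(1R,3Z)-1-chlorohex-3-en-5-yn-1-yl]oxepan-4-ol | C#C/C=C\C[C@@H](Cl)[C@H]1C[C@@H](O)[C@H](Cl)C[C@H]([C@H](Br)CC)O1
F5 | step 12 | (2R,7R)-2-[(1R)-1-bromopropyl]-7-[(1R)-1-chloro-4-(trimethylsilyl)but-3-yn-1-yl]-2,3,6,7-tetrahydrooxepine | C[Si](C)(C)C#CC[C@@H](Cl)[C@H]1C/C=C\C[C@@H](O1)[C@H](Br)CC
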